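The route rests on cutting the two aryl–carbon bonds at C2 and C5, the ring carbons flanking the oxygen of the oxolane. A single nickel-catalysed, twofold decarboxylative arylation of a bis(N-acyloxyphthalimide) with an arylzinc reagent attaches both syringyl rings and sets C2 and C5, each aryl group entering trans to the silyloxymethyl group on the neighbouring carbon (C3 or C4). The coupling partner is the 2,5-cis-3,4-trans oxolane-2,5-dicarboxylic bis-ester, reached by oxidative cleavage of an enantiopure trans-disubstituted 7-oxanorbornene. All four hydroxyl groups, the phenols included, carry the same silyl group, so one fluoride step ends the route and hydrogenolysis next to the doubly benzylic ring ether is avoided.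

Key step: step 8

Assumption: the two diastereomeric dimenthyl esters formed in step 1 can be separated by crystallisation (supported by chromatography of the liquor), and the configuration of the isomer carried on is confirmed by X-ray analysis with the menthyl groups as internal reference.

Step 1
Reactants: 1 furan; 2 fumaryl chloride ((E)-but-2-enedioyl dichloride); 3 (−)-menthol ((1R,2S,5R)-5-methyl-2-(propan-2-yl)cyclohexan-1-ol)
Product: 5 bis[(1R,2S,5R)-menthyl] (1R,2R,3R,4S)-7-oxabicyclo[2.2.1]hept-5-ene-2,3-dicarboxylate (ester at C2 endo and at C3 exo), via racemic diacyl dichloride adduct 4 (not isolated)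
Conditions: 1 (excess), Et2O, 0 °C to 25 °C, dark; then 3 (2.2 equiv), pyridine, DMAP (cat.), CH2Cl2, 0 °C to 25 °C; fractional crystallisation of the diastereomers
Reagents that add atoms: (−)-menthol (second equivalent of 3), CC(C)[C@@H]1CC[C@@H](C)C[C@H]1O
Why: The Diels–Alder cycloaddition of furan with the strongly electrophilic fumaryl chloride is suprafacial and so carries the E geometry into the racemic 2-endo,3-exo adduct, and pyridine/DMAP esterification of both acyl chlorides with two equivalents of enantiopure menthol then turns the two enantiomers into diastereomeric diesters from which the (1R,2R,3R,4S) isomer is separated, so the absolute configuration at C2 and C3 comes from a resolution through covalent diastereomers.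

Step 2
Reactants: 5 bis[(1R,2S,5R)-menthyl] (1R,2R,3R,4S)-7-oxabicyclo[2.2.1]hept-5-ene-2,3-dicarboxylate
Product: 6 [(1R,2S,3S,4S)-7-oxabicyclo[2.2.1]hept-5-ene-2,3-diyl]dimethanol (C2 arm endo and C3 arm exo)
Conditions: LiAlH4, THF, 0 °C to 25 °C; aqueous work-up
Reagents that add atoms: none
Why: LiAlH4 reduction of the two esters to primary alcohols runs below the temperature at which the furan adduct would undergo cycloreversion, leaves the four stereocentres and the alkene untouched, and releases both menthol units for recovery.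

Step 3
Reactants: 6 [(1R,2S,3S,4S)-7-oxabicyclo[2.2.1]hept-5-ene-2,3-diyl]dimethanol
Product: 7 (1R,2S,3S,4S)-2,3-bis[(tert-butyldimethylsilyloxy)methyl]-7-oxabicyclo[2.2.1]hept-5-ene
Conditions: TBSCl (2.4 equiv), imidazole, DMF, 25 °C
Reagents that add atoms: tert-butyldimethylsilyl chloride (two equivalents), CC(C)(C)[Si](C)(C)Cl
Why: Imidazole-promoted silylation of the two unhindered primary alcohols is routine and installs bulky groups that later shield one face of each neighbouring α-oxy carbon.

Step 4
Reactants: 7 (1R,2S,3S,4S)-2,3-bis[(tert-butyldimethylsilyloxy)methyl]-7-oxabicyclo[2.2.1]hept-5-ene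
Product: 9 (2R,3S,4S,5S)-3,4-bis[(tert-butyldimethylsilyloxy)methyl]oxolane-2,5-dicarboxylic acid, via oxolane-2,5-dicarbaldehyde 8 (not isolated)
Conditions: RuCl3·xH2O (cat.), NaIO4, EtOAc/MeCN/H2O, 0 °C to 25 °C
Reagents that add atoms: sodium periodate, [Na+].[O-]I(=O)(=O)=O; water, O
Why: Catalytic RuO4 generated from RuCl3 and NaIO4 (oxidative alkene cleavage) cuts the strained C5=C6 bond through the dialdehyde to two carboxylic acids, and because both bridgehead carbons were joined to the alkene bridge on the same face the acids emerge 2,5-cis on an oxolane whose C3 and C4 centres are not touched.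

Step 5
Reactants: 9 (2R,3S,4S,5S)-3,4-bis[(tert-butyldimethylsilyloxy)methyl]oxolane-2,5-dicarboxylic acid; 10 N-hydroxyphthalimide
Product: 11 bis(1,3-dioxoisoindolin-2-yl) (2R,3S,4S,5S)-3,4-bis[(tert-butyldimethylsilyloxy)methyl]oxolane-2,5-dicarboxylate
Conditions: 10 (2.2 equiv), N,N'-diisopropylcarbodiimide (2.4 equiv), DMAP (cat.), CH2Cl2, 25 °C
Reagents that add atoms: N-hydroxyphthalimide (second equivalent of 10), O=C1c2ccccc2C(=O)N1O
Why: Carbodiimide-mediated (Steglich-type) esterification of both acids, each with one equivalent of N-hydroxyphthalimide, gives the redox-active bis-ester, any bridged anhydride formed from the cis diacid being reopened by the N-hydroxy imide and activated again, and any epimerisation next to the activated esters being harmless because C2 and C5 are reset in step 8.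

Step 6
Reactants: 12 4-bromo-2,6-dimethoxyphenol
Product: 13 (4-bromo-2,6-dimethoxyphenoxy)(tert-butyl)dimethylsilane
Conditions: TBSCl, imidazole, DMF, 25 °C
Reagents that add atoms: tert-butyldimethylsilyl chloride, CC(C)(C)[Si](C)(C)Cl
Why: Imidazole-promoted silylation masks the acidic phenol before metalation and uses a group that the final fluoride step removes together with the alkyl silyl ethers.

Step 7
Reactants: 13 (4-bromo-2,6-dimethoxyphenoxy)(tert-butyl)dimethylsilane
Product: 15 [4-(tert-butyldimethylsilyloxy)-3,5-dimethoxyphenyl]zinc chloride (THF solution used directly), via arylmagnesium bromide 14 (not isolated)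
Conditions: Mg turnings, LiCl, THF, 25 °C; then ZnCl2, THF, 0 °C to 25 °C
Reagents that add atoms: zinc dichloride, Cl[Zn]Cl
Why: LiCl-assisted insertion of magnesium into the aryl bromide followed by transmetalation with ZnCl2 gives the arylzinc nucleophile without an alkyl halide co-product that could enter the nickel cycle, and the para-silyloxy and methoxy groups are inert to both metals.

Step 8
Reactants: 11 bis(1,3-dioxoisoindolin-2-yl) (2R,3S,4S,5S)-3,4-bis[(tert-butyldimethylsilyloxy)methyl]oxolane-2,5-dicarboxylate; 15 [4-(tert-butyldimethylsilyloxy)-3,5-dimethoxyphenyl]zinc chloride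
Product: 18 (2R,3S,4S,5R)-2,5-bis[4-(tert-butyldimethylsilyloxy)-3,5-dimethoxyphenyl]-3,4-bis[(tert-butyldimethylsilyloxy)methyl]oxolane (all-trans), via C2-arylated monoester 16 (not isolated), via C5-arylated monoester 17 (not isolated)
Conditions: NiCl2·glyme (40 mol%), 4,4'-di-tert-butyl-2,2'-bipyridine (80 mol%), 15 (6 equiv), THF/DMF, 25 °C
Reagents that add atoms: [4-(tert-butyldimethylsilyloxy)-3,5-dimethoxyphenyl]zinc chloride (second equivalent of 15), COc1cc([Zn]Cl)cc(OC)c1O[Si](C)(C)C(C)(C)C
Why: The arylzinc transmetalates to bipyridine-ligated nickel, the resulting low-valent arylnickel species transfers one electron to an N-acyloxyphthalimide, and the radical anion breaks down to phthalimide anion, CO2 and an α-oxy oxolanyl radical that is captured at nickel and released by C(sp3)–C(sp2) reductive elimination from trivalent nickel, after which the cycle repeats with a second equivalent of 15 at the remaining ester of 16 or 17. The closest known reaction type is the nickel-catalysed decarboxylative Negishi-type arylation of redox-active esters of oxolane-2-carboxylic and furanosyl acids, here run twice on one ring. No ring is closed; the step forms only the C2–aryl and C5–aryl bonds. Both new stereocentres pass through radicals, so the cis relation of the acid groups in 11 is erased; C2 is set by the silyloxymethyl group on C3 and C5 by the one on C4, the arylnickel unit meeting each radical on the face opposite its neighbour. The step therefore needs 2,3-trans and 4,5-trans selectivity at both ends, which the bulky silyloxymethyl groups should secure by 1,2-induction, and in the second event the aryl group already on the far α-carbon lies on the same face as the adjacent substituent and reinforces it. β-Scission is not expected because neither C3 nor C4 carries a leaving group directly, and the excess of arylzinc keeps radical capture ahead of hydrogen abstraction.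

Step 9
Reactants: 18 (2R,3S,4S,5R)-2,5-bis[4-(tert-butyldimethylsilyloxy)-3,5-dimethoxyphenyl]-3,4-bis[(tert-butyldimethylsilyloxy)methyl]oxolane
Product: 19 [(2R,3S,4S,5R)-2,5-bis(4-hydroxy-3,5-dimethoxyphenyl)oxolane-3,4-diyl]dimethanol (target)
Conditions: Bu4NF, AcOH, THF, 0 °C to 25 °C
Reagents that add atoms: none
Why: Buffered fluoride desilylation cleaves the four Si–O bonds and frees both phenols and both primary alcohols in one operation without strong acid or hydrogen, so the doubly benzylic ring ether and the four stereocentres should not be disturbed.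

Compound list

1 | furan | c1ccoc1 | starting material
2 | fumaryl chloride ((E)-but-2-enedioyl dichloride) | O=C(Cl)/C=C/C(=O)Cl | starting material
3 | (−)-menthol ((1R,2S,5R)-5-methyl-2-(propan-2-yl)cyclohexan-1-ol) | CC(C)[C@@H]1CC[C@@H](C)C[C@H]1O | starting material
4 | racemic (1R*,2R*,3R*,4S*)-7-oxabicyclo[2.2.1]hept-5-ene-2,3-dicarbonyl dichloride (2-endo,3-exo; one enantiomer drawn; not isolated) | C1=C[C@@H]2O[C@H]1[C@H](C(=O)Cl)[C@H]2C(=O)Cl | intermediate
5 | bis[(1R,2S,5R)-menthyl] (1R,2R,3R,4S)-7-oxabicyclo[2.2.1]hept-5-ene-2,3-dicarboxylate (C2 ester endo, C3 ester exo) | C1=C[C@@H]2O[C@H]1[C@H](C(=O)O[C@@H]3C[C@H](C)CC[C@H]3C(C)C)[C@H]2C(=O)O[C@@H]4C[C@H](C)CC[C@H]4C(C)C | intermediate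
6 | [(1R,2S,3S,4S)-7-oxabicyclo[2.2.1]hept-5-ene-2,3-diyl]dimethanol (C2 arm endo, C3 arm exo) | C1=C[C@@H]2O[C@H]1[C@H](CO)[C@H]2CO | intermediate
7 | (1R,2S,3S,4S)-2,3-bis[(tert-butyldimethylsilyloxy)methyl]-7-oxabicyclo[2.2.1]hept-5-ene | C1=C[C@@H]2O[C@H]1[C@H](CO[Si](C)(C)C(C)(C)C)[C@H]2CO[Si](C)(C)C(C)(C)C | intermediate
8 | (2R,3S,4S,5S)-3,4-bis[(tert-butyldimethylsilyloxy)methyl]oxolane-2,5-dicarbaldehyde (not isolated) | O=C[C@@H]1O[C@H](C=O)[C@H](CO[Si](C)(C)C(C)(C)C)[C@H]1CO[Si](C)(C)C(C)(C)C | intermediate
9 | (2R,3S,4S,5S)-3,4-bis[(tert-butyldimethylsilyloxy)methyl]oxolane-2,5-dicarboxylic acid (acids 2,5-cis; C3/C4 trans) | OC(=O)[C@@H]1O[C@H](C(=O)O)[C@H](CO[Si](C)(C)C(C)(C)C)[C@H]1CO[Si](C)(C)C(C)(C)C | intermediate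
10 | N-hydroxyphthalimide (2-hydroxyisoindoline-1,3-dione) | O=C1c2ccccc2C(=O)N1O | starting material
11 | bis(1,3-dioxoisoindolin-2-yl) (2R,3S,4S,5S)-3,4-bis[(tert-butyldimethylsilyloxy)methyl]oxolane-2,5-dicarboxylate (esters 2,5-cis; C3/C4 trans) | O=C(ON1C(=O)c2ccccc2C1=O)[C@@H]1O[C@H](C(=O)ON2C(=O)c3ccccc3C2=O)[C@H](CO[Si](C)(C)C(C)(C)C)[C@H]1CO[Si](C)(C)C(C)(C)C | intermediate
12 | 4-bromo-2,6-dimethoxyphenol | COc1cc(Br)cc(OC)c1O | starting material
13 | (4-bromo-2,6-dimethoxyphenoxy)(tert-butyl)dimethylsilane | COc1cc(Br)cc(OC)c1O[Si](C)(C)C(C)(C)C | intermediate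
14 | [4-(tert-butyldimethylsilyloxy)-3,5-dimethoxyphenyl]magnesium bromide (not isolated) | COc1cc([Mg]Br)cc(OC)c1O[Si](C)(C)C(C)(C)C | intermediate
15 | [4-(tert-butyldimethylsilyloxy)-3,5-dimethoxyphenyl]zinc chloride | COc1cc([Zn]Cl)cc(OC)c1O[Si](C)(C)C(C)(C)C | intermediate
16 | 1,3-dioxoisoindolin-2-yl (2S,3S,4S,5R)-5-[4-(tert-butyldimethylsilyloxy)-3,5-dimethoxyphenyl]-3,4-bis[(tert-butyldimethylsilyloxy)methyl]oxolane-2-carboxylate (aryl on the former C2 of 11; not isolated) | COc1cc([C@@H]2O[C@H](C(=O)ON3C(=O)c4ccccc4C3=O)[C@H](CO[Si](C)(C)C(C)(C)C)[C@H]2CO[Si](C)(C)C(C)(C)C)cc(OC)c1O[Si](C)(C)C(C)(C)C | intermediate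
17 | 1,3-dioxoisoindolin-2-yl (2R,3S,4S,5R)-5-[4-(tert-butyldimethylsilyloxy)-3,5-dimethoxyphenyl]-3,4-bis[(tert-butyldimethylsilyloxy)methyl]oxolane-2-carboxylate (aryl on the former C5 of 11; not isolated) | O=C(ON1C(=O)c2ccccc2C1=O)[C@@H]1O[C@@H](c2cc(OC)c(O[Si](C)(C)C(C)(C)C)c(OC)c2)[C@H](CO[Si](C)(C)C(C)(C)C)[C@H]1CO[Si](C)(C)C(C)(C)C | intermediate
18 | (2R,3S,4S,5R)-2,5-bis[4-(tert-butyldimethylsilyloxy)-3,5-dimethoxyphenyl]-3,4-bis[(tert-butyldimethylsilyloxy)methyl]oxolane (all-trans) | COc1cc([C@@H]2O[C@@H](c3cc(OC)c(O[Si](C)(C)C(C)(C)C)c(OC)c3)[C@H](CO[Si](C)(C)C(C)(C)C)[C@H]2CO[Si](C)(C)C(C)(C)C)cc(OC)c1O[Si](C)(C)C(C)(C)C | intermediate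
19 | [(2R,3S,4S,5R)-2,5-bis(4-hydroxy-3,5-dimethoxyphenyl)oxolane-3,4-diyl]dimethanol | COc1cc([C@@H]2O[C@@H](c3cc(OC)c(O)c(OC)c3)[C@H](CO)[C@H]2CO)cc(OC)c1O | target

Total step count: 9
Longest linear sequence: 7 steps (steps 1, 2, 3, 4, 5, 8, 9)

Steps most likely to fail

1. Step 8. The arylzinc may acylate at the activated esters before electron transfer, or the second ester may be lost before its radical is formed. In the first coupling at C2 the aryl group must also enter on the face that still carries the C5 ester across the ring oxygen. Conversion may therefore stall after one coupling, or facial selectivity may be incomplete. The fallback forms the bonds by a polar path under thermodynamic stereocontrol. It sets out from diacid 9. Twofold oxidative decarboxylation with Pb(OAc)4 (pyridine, THF, 25 °C) should give the bis(anomeric acetate) (3S,4S)-3,4-bis[(tert-butyldimethylsilyloxy)methyl]oxolane-2,5-diyl diacetate F1 as a mixture at C2 and C5. Treatment with 2,6-dimethoxyphenol (COc1cccc(OC)c1O, two equivalents or more) and BF3·OEt2 in CH2Cl2 at −78 °C to −20 °C should replace both acetates by Friedel–Crafts attack on the oxocarbenium ions, para to the phenolic hydroxyl. Each aryl group is expected trans to its neighbour, and the electron-rich benzylic ether carbons can equilibrate under the Lewis acid toward the all-trans isomer. This should give 4,4'-{(2R,3S,4S,5R)-3,4-bis[(tert-butyldimethylsilyloxy)methyl]oxolane-2,5-diyl}bis(2,6-dimethoxyphenol) F2. Buffered Bu4NF as in step 9 then removes the two silyl ethers, and the fallback comes back to the route at target 19.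

2. Step 1. The two diastereomeric dimenthyl esters may co-crystallise and co-elute, so the resolution may give no diastereomerically pure ester. The fallback resolves the acid as a salt instead. It sets out from dichloride 4, which is hydrolysed with water/THF to racemic (1R*,2R*,3R*,4S*)-7-oxabicyclo[2.2.1]hept-5-ene-2,3-dicarboxylic acid F3. Fractional crystallisation with 1-phenylethylamine (as the enantiomer that brings the wanted acid out of the liquor) should give bis(1-phenylethylammonium) (1R,2R,3R,4S)-7-oxabicyclo[2.2.1]hept-5-ene-2,3-dicarboxylate F4. Acidification liberates (1R,2R,3R,4S)-7-oxabicyclo[2.2.1]hept-5-ene-2,3-dicarboxylic acid F5, and LiAlH4 in THF at 0 °C to 25 °C reduces it to diol 6, where the route is rejoined.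

3. Step 4. Acid generated during the periodate oxidation may strip a silyl ether, or RuO4 may oxidise further at the ether carbons, so protecting groups may be lost and lactones may form. The fallback cleaves the alkene in stages through the isolated aldehyde. It sets out from 7. Ozonolysis (O3, CH2Cl2/MeOH, −78 °C; then Me2S) gives dialdehyde 8, now isolated. Pinnick oxidation (NaClO2, NaH2PO4, 2-methylbut-2-ene, tBuOH/H2O) takes it to diacid 9, where the route is rejoined. No compound outside the list is made (F0).

Further compounds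

F1 | step 8 | (3S,4S)-3,4-bis[(tert-butyldimethylsilyloxy)methyl]oxolane-2,5-diyl diacetate (mixture at C2 and C5) | CC(=O)OC1OC(OC(C)=O)[C@H](CO[Si](C)(C)C(C)(C)C)[C@H]1CO[Si](C)(C)C(C)(C)C
F2 | step 8 | 4,4'-{(2R,3S,4S,5R)-3,4-bis[(tert-butyldimethylsilyloxy)methyl]oxolane-2,5-diyl}bis(2,6-dimethoxyphenol) | COc1cc([C@@H]2O[C@@H](c3cc(OC)c(O)c(OC)c3)[C@H](CO[Si](C)(C)C(C)(C)C)[C@H]2CO[Si](C)(C)C(C)(C)C)cc(OC)c1O
F3 | step 1 | racemic (1R*,2R*,3R*,4S*)-7-oxabicyclo[2.2.1]hept-5-ene-2,3-dicarboxylic acid (one enantiomer drawn) | C1=C[C@@H]2O[C@H]1[C@H](C(=O)O)[C@H]2C(=O)O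
F4 | step 1 | bis(1-phenylethylammonium) (1R,2R,3R,4S)-7-oxabicyclo[2.2.1]hept-5-ene-2,3-dicarboxylate (single amine enantiomer, drawn without its configuration) | C1=C[C@@H]2O[C@H]1[C@H](C(=O)[O-])[C@H]2C(=O)[O-].CC([NH3+])c1ccccc1.CC([NH3+])c1ccccc1
F5 | step 1 | (1R,2R,3R,4S)-7-oxabicyclo[2.2.1]hept-5-ene-2,3-dicarboxylic acid | C1=C[C@@H]2O[C@H]1[C@H](C(=O)O)[C@H]2C(=O)O
F0 | step 4 | none | none
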